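**Retrosynthetic overview**
1. C8 ester: target ⇒ diol 11 + silyl-protected orsellinoyl chloride 14 (from orsellinic acid 12).
2. Ring B (formed second): C5=C4a by intramolecular aldol condensation; key bond C6–C7 by adding an acetyl-anion equivalent (1-ethoxyvinyl metal) to the C7 methyl ketone of 8 under chelation by the free C8 hydroxyl, which sets C7.
3. 8 ⇒ silyloxydiene 5 + methylglyoxal by an enantioselective Mukaiyama aldol, which sets C8 and C8a.
4. Ring A (formed first): dihydropyranone 4 from (3E)-pent-3-en-2-one and 3-chloropropanoyl chloride (C-acylation, then O-alkylative closure).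

Assumption: atom labels C1–C8a follow the 1H-isochromene numbering of the target and are used for the same atoms in every intermediate; methylglyoxal is used as the anhydrous monomer distilled from the commercial 40 % aqueous solution.

**Step 1**
Reactants: 1 (3E)-pent-3-en-2-one; 2 3-chloropropanoyl chloride
Product: 4 6-[(1E)-prop-1-en-1-yl]-2,3-dihydro-4H-pyran-4-one, via chlorodiketone 3 (not isolated)
Conditions: 1 (2.0 equiv), LiN(SiMe3)2 (2.0 equiv), THF, −78 °C; 2 (1.0 equiv), −78 → 0 °C; then NaI (10 mol %), DMPU, 50 °C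
Reagents that add atoms: none
Why: Claisen-type C-acylation of the kinetic methyl-side lithium enolate gives the β-diketone, whose lithium enolate closes ring A by 6-exo-tet O-alkylation on the primary chloride (C-alkylation would need a four-membered ring); no stereocenter is formed.

**Step 2**
Reactants: 4 6-[(1E)-prop-1-en-1-yl]-2,3-dihydro-4H-pyran-4-one
Product: 5 trimethyl({6-[(1E)-prop-1-en-1-yl]-2H-pyran-4-yl}oxy)silane
Conditions: LiN(i-Pr)2, TMSCl, THF, −78 °C; non-aqueous work-up, used at once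
Reagents that add atoms: trimethylsilyl chloride, C[Si](C)(C)Cl
Why: Kinetic α'-deprotonation of the vinylogous ester at C8a and O-silylation (silyl enol ether formation) give a Danishefsky-type silyloxydiene that is most nucleophilic at C8a; no stereocenter is formed.

**Step 3**
Reactants: 5 trimethyl({6-[(1E)-prop-1-en-1-yl]-2H-pyran-4-yl}oxy)silane; 6 methylglyoxal (2-oxopropanal)
Product: 8 (3S)-3-[(1S)-1-hydroxy-2-oxopropyl]-6-[(1E)-prop-1-en-1-yl]-2,3-dihydro-4H-pyran-4-one, via silyl ether 7 (not isolated)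
Conditions: Cu(OTf)2 (10 mol %), (S,S)-t-Bu-box (11 mol %), THF, −78 °C; then 1 M HCl, THF, 0 °C
Reagents that add atoms: none
Why: Proposed new method: methylglyoxal should bind divalent copper in the square-planar bis(oxazoline) complex through both carbonyl oxygens, as pyruvate esters and vicinal diketones do, so that the more electrophilic aldehyde carbon is attacked on its si face (the tert-butyl groups shield the re face) by C8a of the silyloxydiene through an open antiperiplanar transition state, giving the syn (3S,1'S) adduct and setting C8 and C8a; the closest known reaction type is the Cu(OTf)2/bis(oxazoline)-catalysed enantioselective Mukaiyama aldol addition of enolsilanes to chelating 1,2-dicarbonyl electrophiles.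

**Step 4 (key step)**
Reactants: 8 (3S)-3-[(1S)-1-hydroxy-2-oxopropyl]-6-[(1E)-prop-1-en-1-yl]-2,3-dihydro-4H-pyran-4-one
Product: 11 (7R,8S,8aS)-7,8-dihydroxy-7-methyl-3-[(1E)-prop-1-en-1-yl]-1,7,8,8a-tetrahydro-6H-isochromen-6-one, via enol ether diol 9 (not isolated), via hydroxy diketone 10 (not isolated)
Conditions: CH2=C(OEt)Li (3 equiv; from ethyl vinyl ether, t-BuLi, THF, −78 → 0 °C), MgBr2·OEt2 (3 equiv), THF–CH2Cl2, −78 °C; aq. NH4Cl; then TsOH·H2O (0.2 equiv), THF–H2O, rt, then PhMe, 50 °C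
Reagents that add atoms: (1-ethoxyvinyl)magnesium bromide, C=C(OCC)[Mg]Br (made in the flask from ethyl vinyl ether, C=COCC); water, O
Why: Acyl-anion (umpolung) addition: the magnesium alkoxide of the C8 hydroxyl and the C7 carbonyl form a five-membered Cram chelate, so the acetyl-anion equivalent attacks anti to C8a and sets (7R) with the C7 hydroxyl trans to the C8 oxygen; acid then unmasks the methyl ketone (enol ether hydrolysis), and its enol closes ring B by intramolecular aldol condensation onto the protonated vinylogous-ester carbonyl C4a, with dehydration to the conjugated dienone.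

**Step 5**
Reactants: 12 orsellinic acid (2,4-dihydroxy-6-methylbenzoic acid)
Product: 13 tert-butyldimethylsilyl 2,4-bis(tert-butyldimethylsilyloxy)-6-methylbenzoate
Conditions: TBSCl (3.3 equiv), imidazole, DMF, rt
Reagents that add atoms: tert-butyldimethylsilyl chloride, CC(C)(C)[Si](C)(C)Cl
Why: Exhaustive silylation masks both phenols as silyl ethers and turns the acid into a silyl ester that can be converted directly into the acid chloride; no stereocenter is involved.

**Step 6**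
Reactants: 13 tert-butyldimethylsilyl 2,4-bis(tert-butyldimethylsilyloxy)-6-methylbenzoate; 11 (7R,8S,8aS)-7,8-dihydroxy-7-methyl-3-[(1E)-prop-1-en-1-yl]-1,7,8,8a-tetrahydro-6H-isochromen-6-one
Product: 15 (7R,8S,8aS)-7-hydroxy-7-methyl-6-oxo-3-[(1E)-prop-1-en-1-yl]-6,7,8,8a-tetrahydro-1H-isochromen-8-yl 2,4-bis(tert-butyldimethylsilyloxy)-6-methylbenzoate, via acid chloride 14 (not isolated)
Conditions: (COCl)2, DMF (cat.), CH2Cl2, 0 °C → rt; then 11, pyridine, DMAP (cat.), CH2Cl2, 0 °C → rt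
Reagents that add atoms: none
Why: The silyl ester is exchanged for the acid chloride under neutral Vilsmeier conditions, and DMAP-catalysed acylation (nucleophilic catalysis) then takes the secondary C8 hydroxyl in preference to the tertiary C7 hydroxyl; acylation at oxygen leaves C7, C8 and C8a untouched.

**Step 7**
Reactants: 15 (7R,8S,8aS)-7-hydroxy-7-methyl-6-oxo-3-[(1E)-prop-1-en-1-yl]-6,7,8,8a-tetrahydro-1H-isochromen-8-yl 2,4-bis(tert-butyldimethylsilyloxy)-6-methylbenzoate
Product: 16 (7R,8S,8aS)-7-hydroxy-7-methyl-6-oxo-3-[(1E)-prop-1-en-1-yl]-6,7,8,8a-tetrahydro-1H-isochromen-8-yl 2,4-dihydroxy-6-methylbenzoate (CNP0130178.5)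
Conditions: HF·pyridine, pyridine, THF, 0 °C
Reagents that add atoms: none
Why: Fluoride-mediated desilylation cleaves the two aryl silyl ethers under buffered, weakly acidic conditions that spare the hindered aryl ester, the tertiary ketol and the dienone; no stereocenter is affected.

**Compound list**
1 | (3E)-pent-3-en-2-one | C/C=C/C(C)=O | starting material
2 | 3-chloropropanoyl chloride | ClCCC(Cl)=O | starting material
3 | (6E)-1-chlorooct-6-ene-3,5-dione | C/C=C/C(=O)CC(=O)CCCl | intermediate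
4 | 6-[(1E)-prop-1-en-1-yl]-2,3-dihydro-4H-pyran-4-one | C/C=C/C1=CC(=O)CCO1 | intermediate
5 | trimethyl({6-[(1E)-prop-1-en-1-yl]-2H-pyran-4-yl}oxy)silane | C/C=C/C1=CC(O[Si](C)(C)C)=CCO1 | intermediate
6 | methylglyoxal (2-oxopropanal) | CC(=O)C=O | starting material
7 | (3S)-3-[(1S)-2-oxo-1-(trimethylsilyloxy)propyl]-6-[(1E)-prop-1-en-1-yl]-2,3-dihydro-4H-pyran-4-one | C/C=C/C1=CC(=O)[C@H]([C@H](O[Si](C)(C)C)C(C)=O)CO1 | intermediate
8 | (3S)-3-[(1S)-1-hydroxy-2-oxopropyl]-6-[(1E)-prop-1-en-1-yl]-2,3-dihydro-4H-pyran-4-one | C/C=C/C1=CC(=O)[C@H]([C@H](O)C(C)=O)CO1 | intermediate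
9 | (3S)-3-[(1S,2R)-3-ethoxy-1,2-dihydroxy-2-methylbut-3-en-1-yl]-6-[(1E)-prop-1-en-1-yl]-2,3-dihydro-4H-pyran-4-one | C/C=C/C1=CC(=O)[C@H]([C@H](O)[C@@](C)(O)C(=C)OCC)CO1 | intermediate
10 | (3S)-3-[(1S,2R)-1,2-dihydroxy-2-methyl-3-oxobutyl]-6-[(1E)-prop-1-en-1-yl]-2,3-dihydro-4H-pyran-4-one | C/C=C/C1=CC(=O)[C@H]([C@H](O)[C@@](C)(O)C(C)=O)CO1 | intermediate
11 | (7R,8S,8aS)-7,8-dihydroxy-7-methyl-3-[(1E)-prop-1-en-1-yl]-1,7,8,8a-tetrahydro-6H-isochromen-6-one | C/C=C/C1=CC2=CC(=O)[C@](C)(O)[C@@H](O)[C@@H]2CO1 | intermediate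
12 | orsellinic acid (2,4-dihydroxy-6-methylbenzoic acid) | Cc1cc(O)cc(O)c1C(=O)O | starting material
13 | tert-butyldimethylsilyl 2,4-bis(tert-butyldimethylsilyloxy)-6-methylbenzoate | Cc1cc(O[Si](C)(C)C(C)(C)C)cc(O[Si](C)(C)C(C)(C)C)c1C(=O)O[Si](C)(C)C(C)(C)C | intermediate
14 | 2,4-bis(tert-butyldimethylsilyloxy)-6-methylbenzoyl chloride | Cc1cc(O[Si](C)(C)C(C)(C)C)cc(O[Si](C)(C)C(C)(C)C)c1C(Cl)=O | intermediate
15 | (7R,8S,8aS)-7-hydroxy-7-methyl-6-oxo-3-[(1E)-prop-1-en-1-yl]-6,7,8,8a-tetrahydro-1H-isochromen-8-yl 2,4-bis(tert-butyldimethylsilyloxy)-6-methylbenzoate | C/C=C/C1=CC2=CC(=O)[C@](C)(O)[C@@H](OC(=O)c3c(C)cc(O[Si](C)(C)C(C)(C)C)cc3O[Si](C)(C)C(C)(C)C)[C@@H]2CO1 | intermediate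
16 | (7R,8S,8aS)-7-hydroxy-7-methyl-6-oxo-3-[(1E)-prop-1-en-1-yl]-6,7,8,8a-tetrahydro-1H-isochromen-8-yl 2,4-dihydroxy-6-methylbenzoate | C/C=C/C1=CC2=CC(=O)[C@](C)(O)[C@@H](OC(=O)c3c(C)cc(O)cc3O)[C@@H]2CO1 | target

**Step count**
Total: 7 steps. Longest linear sequence: 6 steps (1, 2, 3, 4, 6, 7); step 5 is a one-step side branch.

**Steps most likely to fail, with fallbacks**

Step 3. Monomeric methylglyoxal is awkward to handle and has no direct precedent with this catalyst, so yield, ee or the syn/anti ratio may be poor. The fallback sets out from 5 and swaps the electrophile for ethyl glyoxylate, a standard two-point-binding aldehyde, building the methyl ketone afterwards. Cu(OTf)2/(S,S)-t-Bu-box in THF at −78 °C gives ethyl (2S)-2-[(3S)-4-oxo-6-[(1E)-prop-1-en-1-yl]-3,4-dihydro-2H-pyran-3-yl]-2-(trimethylsilyloxy)acetate F1, and 1 M HCl frees ethyl (2S)-2-hydroxy-2-[(3S)-4-oxo-6-[(1E)-prop-1-en-1-yl]-3,4-dihydro-2H-pyran-3-yl]acetate F2. Me(MeO)NH·HCl with i-PrMgCl (THF, −20 °C) converts this into (2S)-2-hydroxy-N-methoxy-N-methyl-2-[(3S)-4-oxo-6-[(1E)-prop-1-en-1-yl]-3,4-dihydro-2H-pyran-3-yl]acetamide F3, and MeMgBr (THF, −78 °C) gives methyl ketone 8, where the route resumes.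

Step 4. The basic vinyl metal may enolise the ketone or trigger retro-aldol cleavage of 8, and the acid stage may dehydrate the C8 carbinol before ring B closes. A reversible shift of the ring oxygen in 8 (C8–OH adding to C3) is also possible, but that isomer cannot close ring B and should drain back. The fallback sets out from 8 and uses a small, weakly basic masked acetyl anion. HC≡CMgBr (3 equiv, THF, −78 → −20 °C) adds under the same chelation control to give (3S)-3-[(1S,2S)-1,2-dihydroxy-2-methylbut-3-yn-1-yl]-6-[(1E)-prop-1-en-1-yl]-2,3-dihydro-4H-pyran-4-one F4. Markovnikov hydration of the alkyne with Ph3PAuNTf2 (2 mol %) in wet dioxane at rt then gives hydroxy diketone 10, where the route resumes, and 10 is cyclised separately with TsOH as in step 4.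

Step 6. The C8 hydroxyl is flanked by a quaternary and a tertiary carbon, the acid chloride is 2,6-disubstituted, and the product can lose the carboxylate by vinylogous elimination under base. The fallback sets out from 12 and makes the alcohol the nucleophile. Acetone, (CF3CO)2O and CF3CO2H give 7-hydroxy-2,2,5-trimethyl-4H-1,3-benzodioxin-4-one F5, and TBSCl/imidazole gives 7-(tert-butyldimethylsilyloxy)-2,2,5-trimethyl-4H-1,3-benzodioxin-4-one F6. The lithium alkoxide of 11 (LiN(SiMe3)2, THF, −78 → 0 °C) opens F6 with loss of acetone to give (7R,8S,8aS)-7-hydroxy-7-methyl-6-oxo-3-[(1E)-prop-1-en-1-yl]-6,7,8,8a-tetrahydro-1H-isochromen-8-yl 4-(tert-butyldimethylsilyloxy)-2-hydroxy-6-methylbenzoate F7. HF·pyridine (THF, 0 °C) then gives 16, where the route ends.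

**Further compounds**
F1 | step 3 | ethyl (2S)-2-[(3S)-4-oxo-6-[(1E)-prop-1-en-1-yl]-3,4-dihydro-2H-pyran-3-yl]-2-(trimethylsilyloxy)acetate | C/C=C/C1=CC(=O)[C@H]([C@H](O[Si](C)(C)C)C(=O)OCC)CO1
F2 | step 3 | ethyl (2S)-2-hydroxy-2-[(3S)-4-oxo-6-[(1E)-prop-1-en-1-yl]-3,4-dihydro-2H-pyran-3-yl]acetate | C/C=C/C1=CC(=O)[C@H]([C@H](O)C(=O)OCC)CO1
F3 | step 3 | (2S)-2-hydroxy-N-methoxy-N-methyl-2-[(3S)-4-oxo-6-[(1E)-prop-1-en-1-yl]-3,4-dihydro-2H-pyran-3-yl]acetamide | C/C=C/C1=CC(=O)[C@H]([C@H](O)C(=O)N(C)OC)CO1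
F4 | step 4 | (3S)-3-[(1S,2S)-1,2-dihydroxy-2-methylbut-3-yn-1-yl]-6-[(1E)-prop-1-en-1-yl]-2,3-dihydro-4H-pyran-4-one | C/C=C/C1=CC(=O)[C@H]([C@H](O)[C@@](C)(O)C#C)CO1
F5 | step 6 | 7-hydroxy-2,2,5-trimethyl-4H-1,3-benzodioxin-4-one | CC1(C)OC(=O)c2c(C)cc(O)cc2O1
F6 | step 6 | 7-(tert-butyldimethylsilyloxy)-2,2,5-trimethyl-4H-1,3-benzodioxin-4-one | CC1(C)OC(=O)c2c(C)cc(O[Si](C)(C)C(C)(C)C)cc2O1
F7 | step 6 | (7R,8S,8aS)-7-hydroxy-7-methyl-6-oxo-3-[(1E)-prop-1-en-1-yl]-6,7,8,8a-tetrahydro-1H-isochromen-8-yl 4-(tert-butyldimethylsilyloxy)-2-hydroxy-6-methylbenzoate | C/C=C/C1=CC2=CC(=O)[C@](C)(O)[C@@H](OC(=O)c3c(C)cc(O[Si](C)(C)C(C)(C)C)cc3O)[C@@H]2CO1
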